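**Strategy.** The target is a 7,9-diacyloxylongipin-2-en-1-one (longipinane numbering). Everything rests on the C4–C5 bond, which the cyclobutane (C4, C5, C11, C10) and the cyclohexenone (C1, C2, C3, C4, C5, C11) share. The precursor is a cis-fused bicyclo[5.4.0]undecane: a cycloheptane with a C5 mesylate, fused at C10–C11 to a 3-methoxycyclohexenone whose carbonyl still sits at C3. Kinetic enolisation at C4 and rear-side displacement at C5 close both rings in one operation and fix C4 and C5. One catalytic aldol sets C7. Hydroxyl-directed hydride transfers relay it to C9 and C5, and the C9 silyl ether steers the Diels–Alder reaction that sets C10 and C11. Methyllithium and acid then move the carbonyl to C1.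

Key step: step 11

Numbering (longipinane):
- C1 = ring C=O, C2 = CH=, C3 = C(CH3)=
- C4 = CH next to C3, C5 = CH next to C6, C6 = C(CH3)2
- C7 = CH–O (senecioate), C8 = CH2, C9 = CH–O (angelate)
- C10 = C(CH3), C11 = CH next to C1

Assumption: the (S,S)-ProPhenol/zinc catalyst is taken to deliver the enolate to the Re face of aldehyde 2 (3R product). If the sense is opposite, the (R,R)-ligand is used.

## Route

Step 1
Reactants: 1 3-methylbut-3-en-2-one; 2 methyl 2,2-dimethyl-3-oxopropanoate
Product: 3 methyl (3R)-3-hydroxy-2,2,6-trimethyl-5-oxohept-6-enoate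
Conditions: (S,S)-ProPhenol (10 mol %), Et2Zn (20 mol %), 4 Å MS, THF, 0 °C
Reagents that add atoms: none
Why: Direct catalytic asymmetric aldol addition with a dinuclear zinc ProPhenol catalyst, a reaction type known for methyl vinyl ketones and alpha-branched aldehydes; 1 can be enolised only at its methyl group, 2 cannot be enolised, and the chiral zinc pocket sets C7.

Step 2
Reactants: 3 methyl (3R)-3-hydroxy-2,2,6-trimethyl-5-oxohept-6-enoate
Product: 4 methyl (3R,5R)-3,5-dihydroxy-2,2,6-trimethylhept-6-enoate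
Conditions: Me4NBH(OAc)3, MeCN/AcOH, −35 °C
Reagents that add atoms: none
Why: Evans–Saksena reduction, in which the C7 hydroxyl binds the acyloxyborohydride and hydride is delivered through a chair-like six-membered transition state, should give the 1,3-anti diol and so set C9, while the ester stays inert.

Step 3
Reactants: 4 methyl (3R,5R)-3,5-dihydroxy-2,2,6-trimethylhept-6-enoate
Product: 5 methyl (3R,5R)-5-(tert-butyldimethylsilyloxy)-3-hydroxy-2,2,6-trimethylhept-6-enoate
Conditions: TBSCl (1.05 equiv), imidazole, DMF, 0 °C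
Reagents that add atoms: tert-butyldimethylsilyl chloride, CC(C)(C)[Si](C)(C)Cl
Why: Kinetically selective silyl ether formation, since the allylic C9 hydroxyl (next to an sp2 carbon and a CH2) should react well before the C7 hydroxyl next to quaternary C6; prompt silylation also forestalls delta-lactonisation onto the ester.

Step 4
Reactants: 5 methyl (3R,5R)-5-(tert-butyldimethylsilyloxy)-3-hydroxy-2,2,6-trimethylhept-6-enoate
Product: 7 (5R,7R)-7-(tert-butyldimethylsilyloxy)-5-hydroxy-4,4,8-trimethylnona-1,8-dien-3-one, via Weinreb amide 6 (not isolated)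
Conditions: MeNH(OMe)·HCl, iPrMgCl, THF, −15 °C; then CH2=CHMgBr, 0 °C; cold 1 M HCl quench
Reagents that add atoms: N,O-dimethylhydroxylamine hydrochloride, CNOC.Cl (stays only in 6); vinylmagnesium bromide, C=C[Mg]Br
Why: Ester-to-ketone conversion through a Weinreb amide in one flask, where the chelated tetrahedral adduct of 6 with the Grignard reagent stops at the ketone stage; no stereocenter is touched.

Step 5
Reactants: 7 (5R,7R)-7-(tert-butyldimethylsilyloxy)-5-hydroxy-4,4,8-trimethylnona-1,8-dien-3-one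
Product: 8 (4R,6R)-4-(tert-butyldimethylsilyloxy)-6-hydroxy-3,7,7-trimethylcyclohept-2-en-1-one
Conditions: second-generation Hoveyda–Grubbs catalyst (5 mol %), toluene (2 mM), 80 °C
Reagents that add atoms: none
Why: Ring-closing metathesis between the acryloyl group and the 1,1-disubstituted alkene, driven by loss of ethene and helped by the gem-dimethyl group, should close the cycloheptenone with the ring-enforced Z C10=C11 bond.

Step 6
Reactants: 9 1,1-dimethoxyethene; 10 acetyl chloride
Product: 11 4,4-dimethoxybut-3-en-2-one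
Conditions: Et3N, Et2O, 0 °C to rt
Reagents that add atoms: none
Why: C-acylation of a ketene acetal by an acid chloride, followed by loss of HCl to the amine, gives the push-pull enone.

Step 7
Reactants: 11 4,4-dimethoxybut-3-en-2-one
Product: 12 3-(tert-butyldimethylsilyloxy)-1,1-dimethoxybuta-1,3-diene
Conditions: TBSOTf, Et3N, Et2O, 0 °C
Reagents that add atoms: tert-butyldimethylsilyl triflate, CC(C)(C)[Si](C)(C)OS(=O)(=O)C(F)(F)F
Why: Soft enolisation and O-silylation at the only enolisable position, the methyl group, gives the 1,1-dialkoxy-3-silyloxydiene.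

Step 8
Reactants: 8 (4R,6R)-4-(tert-butyldimethylsilyloxy)-6-hydroxy-3,7,7-trimethylcyclohept-2-en-1-one; 12 3-(tert-butyldimethylsilyloxy)-1,1-dimethoxybuta-1,3-diene
Product: 15 (4aR,5R,7R,9aR)-5-(tert-butyldimethylsilyloxy)-7-hydroxy-1-methoxy-4a,8,8-trimethyl-4a,5,6,7,8,9a-hexahydro-3H-benzo[7]annulene-3,9(4H)-dione, via TMS ether 13 (not isolated), via cycloadduct 14 (not isolated)
Conditions: N,O-bis(trimethylsilyl)acetamide, CH2Cl2, rt; 12 (3 equiv), 12 kbar, rt; then 1 M HCl, THF, 0 °C
Reagents that add atoms: N,O-bis(trimethylsilyl)acetamide, CC(=N[Si](C)(C)C)O[Si](C)(C)C (stays only in 13 and 14)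
Why: High-pressure Diels–Alder reaction in which the nucleophilic CH2 terminus of the diene bonds to the enone beta-carbon C10 and the acetal carbon to C11, the diene adds opposite to the C9 silyloxy group, and suprafacial addition makes the fusion cis (sets C10 and C11); the acid work-up hydrolyses the silyl enol ether, eliminates one methanol and frees the C7 hydroxyl.

Step 9
Reactants: 15 (4aR,5R,7R,9aR)-5-(tert-butyldimethylsilyloxy)-7-hydroxy-1-methoxy-4a,8,8-trimethyl-4a,5,6,7,8,9a-hexahydro-3H-benzo[7]annulene-3,9(4H)-dione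
Product: 16 (4aR,5R,7R,9R,9aS)-5-(tert-butyldimethylsilyloxy)-9-hydroxy-1-methoxy-4a,8,8-trimethyl-3-oxo-4,4a,5,6,7,8,9,9a-octahydro-3H-benzo[7]annulen-7-yl benzoate
Conditions: PhCHO (5 equiv), SmI2 (0.3 equiv), THF, −10 °C
Reagents that add atoms: benzaldehyde, O=Cc1ccccc1
Why: Evans–Tishchenko reaction, in which the C7 hydroxyl forms a samarium-bound hemiacetal with benzaldehyde and passes its hydride to the C5 ketone through a chair-like transition state, should give the 1,3-anti C5 alcohol and at the same time cap C7 as a benzoate without alpha-hydrogens; the vinylogous ester has no directing hydroxyl and stays.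

Step 10
Reactants: 16 the C5 alcohol, C7 benzoate of step 9
Product: 17 (4aR,5R,7R,9R,9aS)-5-(tert-butyldimethylsilyloxy)-1-methoxy-4a,8,8-trimethyl-9-(methylsulfonyloxy)-3-oxo-4,4a,5,6,7,8,9,9a-octahydro-3H-benzo[7]annulen-7-yl benzoate
Conditions: MsCl, Et3N, CH2Cl2, 0 °C
Reagents that add atoms: methanesulfonyl chloride, CS(=O)(=O)Cl
Why: Mesylation by way of sulfene, which tolerates hindered secondary alcohols, proceeds with retention at C5.

Step 11
Reactants: 17 the C5 mesylate of step 10
Product: 18 (4S,5R,7R,9R,10S,11R)-7-benzoyloxy-9-(tert-butyldimethylsilyloxy)-1-methoxy-12-norlongipin-1-en-3-one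
Conditions: KN(SiMe3)2 (1.05 equiv), THF (5 mM), −78 °C; then 18-crown-6, −78 to 45 °C
Reagents that add atoms: none
Why: The base removes a C4 proton, the kinetic alpha-prime site of the 3-methoxyenone, and the enolate carbon displaces the C5 mesylate from the rear (SN2). The closest known reaction type is the intramolecular alkylation of a ketone enolate by a secondary sulfonate across a cis-fused bicycle, an established way to close a cyclobutane. The new C4–C5 bond closes the cyclobutane C4–C5–C11–C10 in a 4-(enolexo)-exo-tet mode and by the same bond the six-membered ring C1–C2–C3–C4–C5–C11 that bridges it. C5 is set by inversion of the mesylate, which stands anti to the C7 oxygen and so points away from C4, and C4 is set by the cis fusion, because C4 can reach C5 only on the face where C11 carries it. The step needs C-alkylation at C4 instead of deprotonation at C11 with loss of mesylate. This is secured by the kinetic base without a proton source, by the bridgehead enol ether that O-alkylation would require, and by the absence of hydrogen on C6.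

Step 12
Reactants: 18 (4S,5R,7R,9R,10S,11R)-7-benzoyloxy-9-(tert-butyldimethylsilyloxy)-1-methoxy-12-norlongipin-1-en-3-one
Product: 20 (4R,5S,7R,9R,10R,11R)-9-(tert-butyldimethylsilyloxy)-7-hydroxylongipin-2-en-1-one, via tertiary allylic alcohol 19 (not isolated)
Conditions: MeLi (4 equiv), Et2O, −78 to 0 °C; then 1 M HCl, THF, 0 °C
Reagents that add atoms: methyllithium, [Li]C; water, O
Why: Stork–Danheiser transposition, in which MeLi adds 1,2 to the C3 carbonyl (and cleaves the benzoate) and acid ionises the tertiary allylic alcohol to an oxocarbenium-stabilised cation that water captures at C1, gives the 3-methyl enone; the transient C3 carbinol center vanishes and the other centers are untouched.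

Step 13
Reactants: 20 (4R,5S,7R,9R,10R,11R)-9-(tert-butyldimethylsilyloxy)-7-hydroxylongipin-2-en-1-one; 21 3-methylbut-2-enoyl chloride
Product: 22 (4R,5S,7R,9R,10R,11R)-9-(tert-butyldimethylsilyloxy)-7-(3-methylbut-2-enoyloxy)longipin-2-en-1-one
Conditions: pyridine, DMAP (cat.), CH2Cl2, 0 °C to rt
Reagents that add atoms: none
Why: DMAP-catalysed acylation of the only free hydroxyl with retention at C7; pyridine in place of a trialkylamine limits vinylketene formation and thus deconjugation of the senecioate.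

Step 14
Reactants: 22 (4R,5S,7R,9R,10R,11R)-9-(tert-butyldimethylsilyloxy)-7-(3-methylbut-2-enoyloxy)longipin-2-en-1-one
Product: 23 (4R,5S,7R,9R,10R,11R)-9-hydroxy-7-(3-methylbut-2-enoyloxy)longipin-2-en-1-one
Conditions: HF·pyridine, THF, 0 °C to rt
Reagents that add atoms: none
Why: Fluoride-driven desilylation under mildly acidic conditions should spare the enone and the ester and avoid base-induced acyl migration.

Step 15
Reactants: 23 (4R,5S,7R,9R,10R,11R)-9-hydroxy-7-(3-methylbut-2-enoyloxy)longipin-2-en-1-one; 24 angelic acid ((Z)-2-methylbut-2-enoic acid)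
Product: 26 (4R,5S,7R,9R,10R,11R)-9-angeloyloxy-7-senecioyloxylongipin-2-en-1-one (target), via mixed anhydride 25 (not isolated)
Conditions: 24, 2,4,6-trichlorobenzoyl chloride, Et3N, toluene, rt; then 23, 75 °C
Reagents that add atoms: 2,4,6-trichlorobenzoyl chloride, O=C(Cl)c1c(Cl)cc(Cl)cc1Cl (stays only in 25)
Why: Yamaguchi-type mixed-anhydride esterification without a nucleophilic catalyst, a protocol known to keep the Z geometry of angelates on hindered alcohols, acylates C9 with retention.

## Compound list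

1 | 3-methylbut-3-en-2-one | CC(=O)C(C)=C | starting material
2 | methyl 2,2-dimethyl-3-oxopropanoate | COC(=O)C(C)(C)C=O | starting material
3 | methyl (3R)-3-hydroxy-2,2,6-trimethyl-5-oxohept-6-enoate | C=C(C)C(=O)C[C@@H](O)C(C)(C)C(=O)OC | intermediate
4 | methyl (3R,5R)-3,5-dihydroxy-2,2,6-trimethylhept-6-enoate | C=C(C)[C@H](O)C[C@@H](O)C(C)(C)C(=O)OC | intermediate
5 | methyl (3R,5R)-5-(tert-butyldimethylsilyloxy)-3-hydroxy-2,2,6-trimethylhept-6-enoate | C=C(C)[C@H](O[Si](C)(C)C(C)(C)C)C[C@@H](O)C(C)(C)C(=O)OC | intermediate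
6 | (3R,5R)-5-(tert-butyldimethylsilyloxy)-3-hydroxy-N-methoxy-N,2,2,6-tetramethylhept-6-enamide (Weinreb amide) | C=C(C)[C@H](O[Si](C)(C)C(C)(C)C)C[C@@H](O)C(C)(C)C(=O)N(C)OC | intermediate
7 | (5R,7R)-7-(tert-butyldimethylsilyloxy)-5-hydroxy-4,4,8-trimethylnona-1,8-dien-3-one | C=C(C)[C@H](O[Si](C)(C)C(C)(C)C)C[C@@H](O)C(C)(C)C(=O)C=C | intermediate
8 | (4R,6R)-4-(tert-butyldimethylsilyloxy)-6-hydroxy-3,7,7-trimethylcyclohept-2-en-1-one | CC(C)(C)[Si](C)(C)O[C@@H]1C[C@@H](O)C(C)(C)C(=O)C=C1C | intermediate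
9 | 1,1-dimethoxyethene | C=C(OC)OC | starting material
10 | acetyl chloride | CC(=O)Cl | starting material
11 | 4,4-dimethoxybut-3-en-2-one | CC(=O)C=C(OC)OC | intermediate
12 | 3-(tert-butyldimethylsilyloxy)-1,1-dimethoxybuta-1,3-diene | C=C(O[Si](C)(C)C(C)(C)C)C=C(OC)OC | intermediate
13 | (4R,6R)-4-(tert-butyldimethylsilyloxy)-3,7,7-trimethyl-6-(trimethylsilyloxy)cyclohept-2-en-1-one | CC(C)(C)[Si](C)(C)O[C@@H]1C[C@@H](O[Si](C)(C)C)C(C)(C)C(=O)C=C1C | intermediate
14 | (4aR,5R,7R,9aS)-3,5-bis(tert-butyldimethylsilyloxy)-1,1-dimethoxy-4a,8,8-trimethyl-7-(trimethylsilyloxy)-1,4,4a,5,6,7,8,9a-octahydro-9H-benzo[7]annulen-9-one (cis-fused cycloadduct) | CC(C)(C)[Si](C)(C)O[C@@H]1C[C@@H](O[Si](C)(C)C)C(C)(C)C(=O)[C@H]2C(OC)(OC)C=C(O[Si](C)(C)C(C)(C)C)C[C@]21C | intermediate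
15 | (4aR,5R,7R,9aR)-5-(tert-butyldimethylsilyloxy)-7-hydroxy-1-methoxy-4a,8,8-trimethyl-4a,5,6,7,8,9a-hexahydro-3H-benzo[7]annulene-3,9(4H)-dione (cis-fused; C5 ketone, C7 OH, C9 OTBS) | CC(C)(C)[Si](C)(C)O[C@@H]1C[C@@H](O)C(C)(C)C(=O)[C@H]2C(OC)=CC(=O)C[C@]21C | intermediate
16 | (4aR,5R,7R,9R,9aS)-5-(tert-butyldimethylsilyloxy)-9-hydroxy-1-methoxy-4a,8,8-trimethyl-3-oxo-4,4a,5,6,7,8,9,9a-octahydro-3H-benzo[7]annulen-7-yl benzoate (C5 OH anti to C7 OBz) | CC(C)(C)[Si](C)(C)O[C@@H]1C[C@@H](OC(=O)c2ccccc2)C(C)(C)[C@H](O)[C@H]3C(OC)=CC(=O)C[C@]31C | intermediate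
17 | (4aR,5R,7R,9R,9aS)-5-(tert-butyldimethylsilyloxy)-1-methoxy-4a,8,8-trimethyl-9-(methylsulfonyloxy)-3-oxo-4,4a,5,6,7,8,9,9a-octahydro-3H-benzo[7]annulen-7-yl benzoate | CC(C)(C)[Si](C)(C)O[C@@H]1C[C@@H](OC(=O)c2ccccc2)C(C)(C)[C@H](OS(C)(=O)=O)[C@H]3C(OC)=CC(=O)C[C@]31C | intermediate
18 | (4S,5R,7R,9R,10S,11R)-7-benzoyloxy-9-(tert-butyldimethylsilyloxy)-1-methoxy-12-norlongipin-1-en-3-one | CC(C)(C)[Si](C)(C)O[C@@H]1C[C@@H](OC(=O)c2ccccc2)C(C)(C)[C@@H]2[C@H]3C(OC)=CC(=O)[C@@H]2[C@]31C | intermediate
19 | 9-(tert-butyldimethylsilyloxy)-1-methoxylongipin-1-ene-3,7-diol (ring centers spatially as in 18; C3 configuration immaterial) | CC(C)(C)[Si](C)(C)O[C@@H]1C[C@@H](O)C(C)(C)[C@@H]2[C@H]3C(OC)=CC(C)(O)[C@@H]2[C@]31C | intermediate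
20 | (4R,5S,7R,9R,10R,11R)-9-(tert-butyldimethylsilyloxy)-7-hydroxylongipin-2-en-1-one | CC(C)(C)[Si](C)(C)O[C@@H]1C[C@@H](O)C(C)(C)[C@@H]2[C@H]3C(=O)C=C(C)[C@@H]2[C@]31C | intermediate
21 | 3-methylbut-2-enoyl chloride | CC(C)=CC(=O)Cl | starting material
22 | (4R,5S,7R,9R,10R,11R)-9-(tert-butyldimethylsilyloxy)-7-(3-methylbut-2-enoyloxy)longipin-2-en-1-one | CC(C)(C)[Si](C)(C)O[C@@H]1C[C@@H](OC(=O)C=C(C)C)C(C)(C)[C@@H]2[C@H]3C(=O)C=C(C)[C@@H]2[C@]31C | intermediate
23 | (4R,5S,7R,9R,10R,11R)-9-hydroxy-7-(3-methylbut-2-enoyloxy)longipin-2-en-1-one | O[C@@H]1C[C@@H](OC(=O)C=C(C)C)C(C)(C)[C@@H]2[C@H]3C(=O)C=C(C)[C@@H]2[C@]31C | intermediate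
24 | angelic acid, (Z)-2-methylbut-2-enoic acid | C/C=C(/C)C(=O)O | starting material
25 | (Z)-2-methylbut-2-enoic 2,4,6-trichlorobenzoic anhydride | C/C=C(/C)C(=O)OC(=O)c1c(Cl)cc(Cl)cc1Cl | intermediate
26 | (4R,5S,7R,9R,10R,11R)-9-angeloyloxy-7-senecioyloxylongipin-2-en-1-one | C/C=C(/C)C(=O)O[C@@H]1C[C@@H](OC(=O)C=C(C)C)C(C)(C)[C@@H]2[C@H]3C(=O)C=C(C)[C@@H]2[C@]31C | target

## Step count and risks

Total step count: 15. Longest linear sequence: 13 (steps 1–5 and 8–15).

**Step 11.** Substitution at C5, flanked by quaternary C6 and tertiary C11, may be too slow. Proton shuffling to C11 followed by loss of methanesulfonate, or participation of the benzoate carbonyl, could then overtake ring closure.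

The fallback replaces the ionic closure by a photochemical one. It sets out from 15 and comes back at 18.
- Benzoylation (BzCl, pyridine, DMAP) would give keto benzoate F1.
- Norrish–Yang cyclisation (light above 300 nm, benzene) follows. The excited C5 ketone abstracts a C4 hydrogen through a six-membered transition state, and the 1,4-biradical closes the same C4–C5 bond to give cyclobutanol F2.
- Methyl oxalyl chloride with DMAP would give tertiary oxalate F3.
- Bu3SnH/AIBN (toluene, 110 °C) would replace the oxalate by hydrogen. The cage allows only one configuration at C5.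

**Step 8.** Cycloaddition to the beta,beta-disubstituted enone may be slower than decay of the ketene-acetal diene, and facial selectivity may erode under forcing conditions.

The fallback uses a removable activating group. It sets out from 8 and comes back at 15.
- Alpha-iodination (I2, pyridine, CH2Cl2) would give iodoenone F4.
- Carbonylation (PdCl2(PPh3)2, CO, MeOH, Et3N) would give enone ester F5.
- The doubly activated F5 should add 12 at ambient pressure to give ester cycloadduct F6.
- Dilute HCl would give vinylogous ester keto ester F7.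
- Krapcho dealkoxycarbonylation (LiCl, wet DMSO, 120 °C), with protonation of C11 on the convex face, removes the activating group.

**Step 9.** The hydride shift may stall at the congested C5 ketone, or C11 may epimerise under the basic samarium alkoxide.

The fallback separates reduction from protection under acidic conditions. It sets out from 15 and comes back at 16.
- Evans–Saksena reduction (Me4NBH(OAc)3, MeCN/AcOH, −20 °C) would give anti diol F8.
- Selective benzoylation of the less hindered C7 hydroxyl (BzCl, pyridine, −20 °C) then follows.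

## Further compounds

F1 | step 11 | keto benzoate (C7 benzoate of 15) | CC(C)(C)[Si](C)(C)O[C@@H]1C[C@@H](OC(=O)c2ccccc2)C(C)(C)C(=O)[C@H]2C(OC)=CC(=O)C[C@]21C
F2 | step 11 | cyclobutanol (5-hydroxy derivative of 18) | CC(C)(C)[Si](C)(C)O[C@@H]1C[C@@H](OC(=O)c2ccccc2)C(C)(C)[C@]2(O)[C@H]3C(OC)=CC(=O)[C@@H]2[C@]31C
F3 | step 11 | tertiary oxalate (C5 methyl oxalate of F2) | CC(C)(C)[Si](C)(C)O[C@@H]1C[C@@H](OC(=O)c2ccccc2)C(C)(C)[C@]2(OC(=O)C(=O)OC)[C@H]3C(OC)=CC(=O)[C@@H]2[C@]31C
F4 | step 8 | iodoenone (2-iodo derivative of 8) | CC(C)(C)[Si](C)(C)O[C@@H]1C[C@@H](O)C(C)(C)C(=O)C(I)=C1C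
F5 | step 8 | enone ester (2-methoxycarbonyl derivative of 8) | CC(C)(C)[Si](C)(C)O[C@@H]1C[C@@H](O)C(C)(C)C(=O)C(C(=O)OC)=C1C
F6 | step 8 | ester cycloadduct (C11 methoxycarbonyl, C1 dimethyl ketal, C3 silyl enol ether) | CC(C)(C)[Si](C)(C)O[C@@H]1C[C@@H](O)C(C)(C)C(=O)[C@@]2(C(=O)OC)C(OC)(OC)C=C(O[Si](C)(C)C(C)(C)C)C[C@]21C
F7 | step 8 | vinylogous ester keto ester (C11 methoxycarbonyl derivative of 15) | CC(C)(C)[Si](C)(C)O[C@@H]1C[C@@H](O)C(C)(C)C(=O)[C@@]2(C(=O)OC)C(OC)=CC(=O)C[C@]21C
F8 | step 9 | anti diol (C5, C7 diol corresponding to 16) | CC(C)(C)[Si](C)(C)O[C@@H]1C[C@@H](O)C(C)(C)[C@H](O)[C@H]2C(OC)=CC(=O)C[C@]21C
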